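## Structural features

The target is a diarylheptanoid closed into an oxane. The ring oxygen joins C1 and C5 of the C1–C7 chain; C1 carries ring B (3,4-dihydroxy-5-methoxyphenyl), C3 a free secondary hydroxyl, and C5 the C6–C7 ethylene tether to ring A (4-hydroxy-3-methoxyphenyl). The stereocentres C1 (S), C3 (R) and C5 (S) are not adjacent: C2 and C4 are methylene spacers and the ring oxygen separates C1 from C5. All three substituents are cis, that is, equatorial on one chair (oxane numbering 2S,4R,6S).

Ring B is a catechol flanked by a methoxyl group and oxidises to an ortho-quinone in air once deprotonated. The C1–O bond is a benzylic ether para to an oxygen, so it is open to acid ionisation and to hydrogenolysis. The carbon skeleton is simple; the real difficulty is to fix three 1,3-related stereocentres, relative and absolute, from one source of chirality and to bring in the oxidisable ring B late.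

The key step uses the fact that C1–C5, with the C3 oxygen and the C5 chain cis, are a cis-2,4-disubstituted cyclopentanone (C1 as carbonyl carbon) once the ring oxygen is removed. Oxygen insertion into the C1–C5 bond gives the six-membered lactone with C3 and C5 already correct and leaves C1 at the acid oxidation level, ready to receive ring B.

## Logic of the disconnections

**18 to 17.** The four O–Si bonds are cut. All three phenols and the C3 hydroxyl are kept silylated to the end because the free catechol of ring B tolerates neither base with air nor hydrogenolysis next to the benzylic C1–O bond. One fluoride treatment then finishes the synthesis. The forward step needs a buffered, oxygen-free fluoride source.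

**17 to 15.** The C1–H bond is cut, which puts C1 at the ketal level. The last stereocentre is thereby set by the ring itself, after C3 and C5 are in place. The forward reduction must deliver hydride axially to the oxocarbenium ion 16 and must stop before the benzylic C–O bond is reduced further.

**15 to 9 and 13.** The C1–aryl bond is cut. This is the convergent point: all of ring B arrives as the aryllithium 14, made from 13, and the lactone carbonyl of 9 is the electrophile. The forward step needs a single addition at low temperature, without enolisation of 9 and loss of the β-silyloxy group.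

**9 to 7 (key).** The O–C5 bond is cut and C1 is rejoined to C5. A 4,6-cis lactone corresponds to an anti-1,3-diol, which is awkward to make in open-chain form, whereas the same relation on a cyclopentane is a 2,4-cis pair that a hydrogenation can set. The forward step, through 8, needs migration of the substituted α-carbon with retention and a buffered medium. The structures of 1, 7 and 9 were checked atom by atom against 18 and need no correction. The carbinol carbon is S in 1, 2 and 6 and R from 7 onward with unchanged geometry, because saturating the alkene inverts the ranking of the two ring branches.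

**7 to 6.** Two C–H bonds are cut (the C4=C5 alkene of the heptanoid numbering is restored). This removes the C5 stereocentre and leaves a single stereocentre that comes from the chiral pool. The forward hydrogenation must add from the face opposite the silyloxy group.

**6 to 2 and 4.** The C5–C6 bond is cut between the enone α-carbon and the tether. The tether comes from the styrene 4 through its borane 5, so no separate two-carbon homologation is needed. The coupling runs in aqueous carbonate, and this sets the one change in the design of the precursor: the ring A phenol carries a triisopropylsilyl group in 4 to 17. An aryl tert-butyldimethylsilyl ether is at risk in that medium; the bulkier group should hold and still leaves in the final fluoride step.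

**2 to 1 and 4 to 3.** A C–I bond and an O–Si bond are cut. Both are one-step functionalisations of catalogue compounds.

**13 to 12 to 10.** The two O–Si bonds of 13 are cut, then the phenolic C–O bond of 12 is traced to the formyl C–C bond of 10. Compound 10 already has bromine para to the central oxygen. Electrophilic bromination of the halogen-free parent catechol would be expected to go para to the outer hydroxyl and ortho to the methoxyl group, giving the wrong isomer, so that route to 13 is not used. The forward Dakin step must be run without air.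

## Other disconnections considered

**Alternative 1:** The cuts are C2–C3 and C3–C4. C3 becomes the carbon of the silyl dithiane A4; C4–C7 with ring A come from the enantiopure alkyl epoxide A2, and C1–C2 with ring B from the aryl epoxide A3. In the forward step lithiated A4 opens A2 at its CH2. HMPA then triggers a 1,4-Brook shift of silicon from carbon to the new alkoxide, which caps the C5 oxygen and regenerates a dithiane anion. That anion opens A3 at its CH2 to give A1.
- In favour: three components, two C–C bonds and the whole C1–C7 chain in one flask; C5 taken from A2; the C1 and C5 oxygens come out differentiated.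
- Against: no ring is formed and only one of three stereocentres is set. C1 is uncontrolled unless A3 is enantiopure. The electron-rich A3 may open at its benzylic carbon. After A1 there remain dithiane removal beside two electron-rich arenes, C–O ring closure, ketone reduction, and hydrogenolysis of three benzyl ethers next to a benzylic ring C–O bond.
- Comparison: on convergence and on C–C bonds made per step A1 is better than the chosen plan, whose key step makes no C–C bond. Mechanistically both rest on well-understood polar steps, so they are equal there. On structure the chosen plan is ahead, because C3 and C5 are locked on a ring before the oxygen is inserted. About five operations would follow A1 against three after 9.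

**Alternative 2:** The cut is C1–C2. The ether A6 already joins C5 and the benzylic C1 through oxygen. In the forward step DDQ abstracts hydride from the benzylic CH2 of A6, and the oxocarbenium ion is captured by the enol acetate carbon through a chair transition state to give A5.
- In favour: ring, C1–C2 bond and C1 stereocentre arise in one step from a C–H bond. The cis selectivity expected from the chair is the equal of the axial hydride delivery in the chosen plan. The step creates a stereocentre where the Baeyer–Villiger step creates none, and on that point it is better.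
- Against: the oxidant must choose the C1 benzylic ether over the two benzyl groups on ring B and over C7. This forces an electron-poor pivalate on ring A and hence two kinds of phenol protection and two kinds of deprotection. The ketone of A5 must still be reduced, and the benzyl ethers must be hydrogenolysed next to the benzylic ring C–O bond. A6 needs its own enantioselective construction of C5.
- Comparison: structurally A5 holds two of the three stereocentres, as 9 does. Mechanistically the hydride abstraction is less predictable on this polyoxygenated substrate than a peracid oxidation. The step count would probably be similar or slightly longer.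

**Alternative 3:** The cut is C4–C5. The cis enol acetal A8 holds C1 with ring B and the acetal carbon C5. In the forward step Me2AlCl opens A8 to an oxocarbenium ion and an aluminium enolate, whose carbon closes onto C5 through a chair to give A7.
- In favour: one purchased or catalytically made stereocentre (C1) is relayed to C5, which equals the chosen plan in its use of a single chiral source. Ring and C–C bond form together, which is better than the chosen key step. Cis-2,6 selectivity should be high.
- Against: A8 needs about three steps of its own, including a carbonyl methylenation. Its ring oxygen at C1 is benzylic and para-oxygenated, so the Lewis acid may ionise C1–O instead of the acetal C–O bond and erode the C1 configuration. A7 again needs ketone reduction and hydrogenolysis of three benzyl ethers.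
- Comparison: the structural outcome equals that of Alternative 2 (A7 against A5). The mechanism is well understood but less safe for this particular aryl group. Step economy is no better than the chosen plan, which ends with a single global desilylation.

Key step: step 5

Assumption: 1, 3 and 10 are taken as catalogue compounds; 3 is used cold and fresh because it polymerises on storage.

## Steps

**Step 1**
Reactants: 1 (S)-4-(tert-butyldimethylsilyloxy)cyclopent-2-en-1-one
Product: 2 (S)-4-(tert-butyldimethylsilyloxy)-2-iodocyclopent-2-en-1-one
Conditions: I2, pyridine/CH2Cl2 (1:1), 0 °C to rt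
Reagents that add atoms: iodine, II
Why: α-Iodination of an enone by pyridine addition, iodination of the enolate and elimination (a Baylis–Hillman-type pathway); the stereocentre is not involved and the silyl ether tolerates the weak base.

**Step 2**
Reactants: 3 2-methoxy-4-vinylphenol (4-vinylguaiacol)
Product: 4 triisopropyl(2-methoxy-4-vinylphenoxy)silane
Conditions: TIPSCl, imidazole, DMF, 0 °C to rt
Reagents that add atoms: triisopropylsilyl chloride, CC(C)[Si](Cl)(C(C)C)C(C)C
Why: Standard silylation of a phenol; the triisopropylsilyl ether is chosen to survive aqueous carbonate in step 3 and still leave with fluoride in step 10.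

**Step 3**
Reactants: 4 triisopropyl(2-methoxy-4-vinylphenoxy)silane, 2 (S)-4-(tert-butyldimethylsilyloxy)-2-iodocyclopent-2-en-1-one
Product: 6 (S)-4-(tert-butyldimethylsilyloxy)-2-{2-[3-methoxy-4-(triisopropylsilyloxy)phenyl]ethyl}cyclopent-2-en-1-one, via B-alkyl-9-BBN adduct 5 (not isolated)
Conditions: 9-BBN, THF, 0 °C to rt; then 2, PdCl2(dppf) (cat.), Ph3As (cat.), Cs2CO3, DMF/THF/H2O, rt
Reagents that add atoms: none
Why: Anti-Markovnikov hydroboration of the styrene followed by B-alkyl Suzuki–Miyaura coupling with the α-iodoenone, a combination known to run at room temperature on 4-silyloxy-2-iodocyclopentenones; the mild temperature should spare the γ-silyloxy enone from elimination.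

**Step 4**
Reactants: 6 (S)-4-(tert-butyldimethylsilyloxy)-2-{2-[3-methoxy-4-(triisopropylsilyloxy)phenyl]ethyl}cyclopent-2-en-1-one
Product: 7 (2S,4R)-4-(tert-butyldimethylsilyloxy)-2-{2-[3-methoxy-4-(triisopropylsilyloxy)phenyl]ethyl}cyclopentan-1-one
Conditions: H2 (1 atm), 5% Rh/Al2O3, EtOAc, rt
Reagents that add atoms: none
Why: Heterogeneous syn-hydrogenation from the face opposite the bulky silyloxy group on the adjacent carbon puts the new C2–H anti to it, so the chain ends cis to the silyloxy group (2S); Rh on alumina in a neutral aprotic solvent is chosen to limit allylic C–O hydrogenolysis, and the cis isomer should be at least as stable as the trans one.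

**Step 5**
Reactants: 7 (2S,4R)-4-(tert-butyldimethylsilyloxy)-2-{2-[3-methoxy-4-(triisopropylsilyloxy)phenyl]ethyl}cyclopentan-1-one
Product: 9 (4R,6S)-4-(tert-butyldimethylsilyloxy)-6-{2-[3-methoxy-4-(triisopropylsilyloxy)phenyl]ethyl}tetrahydro-2H-pyran-2-one, via Criegee adduct 8 (not isolated)
Conditions: mCPBA, NaHCO3, CH2Cl2, 0 °C to rt
Reagents that add atoms: 3-chloroperoxybenzoic acid (mCPBA), OOC(=O)c1cccc(Cl)c1
Why: Baeyer–Villiger oxidation: the peracid adds to the ketone carbonyl to give the tetrahedral Criegee adduct 8, and the ring carbon bearing the arylethyl chain migrates to the proximal peroxide oxygen, antiperiplanar to the breaking O–O bond, as 3-chlorobenzoate leaves. The closest known reaction type is the peracid oxidation of 2-alkylcyclopentanones to 6-alkyltetrahydropyran-2-ones, including ketones with an oxygen substituent at C4. The six-membered ring is closed by ring expansion, a 1,2-shift that inserts oxygen into the existing five-membered ring, not by a cyclisation, so no exo or endo mode applies. No stereocentre is created: the migrating carbon moves with retention because the shift is concerted and suprafacial, and the carbinol carbon is not involved, so the cis relation set in step 4 reappears as (4R,6S) in 9. The step needs regioselectivity, which two features of 7 secure: the migrating carbon is secondary while its competitor is a CH2, and that CH2 is bonded directly to the silyloxy-bearing carbon and so is inductively less able to carry positive charge in the transition state. It also needs chemoselectivity: solid NaHCO3 takes up the 3-chlorobenzoic acid so that neither enolisation toward the α-stereocentre nor β-elimination of silanol competes, and the silylated ring A should not be attacked by the peracid at this temperature.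

**Step 6**
Reactants: 10 5-bromo-2-hydroxy-3-methoxybenzaldehyde
Product: 12 5-bromo-3-methoxybenzene-1,2-diol, via aryl formate 11 (not isolated)
Conditions: 30% H2O2, NaOH, THF/H2O, 0 °C to rt, argon; then HCl (aq)
Reagents that add atoms: hydrogen peroxide, OO
Why: Dakin oxidation of an ortho-hydroxybenzaldehyde: hydroperoxide adds to the aldehyde, the electron-rich aryl group migrates to oxygen to give formate 11, which is saponified in the same flask; the bromine position is fixed by the starting material.

**Step 7**
Reactants: 12 5-bromo-3-methoxybenzene-1,2-diol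
Product: 13 5-bromo-1,2-bis(tert-butyldimethylsilyloxy)-3-methoxybenzene
Conditions: TBSCl, imidazole, DMF, rt
Reagents that add atoms: tert-butyldimethylsilyl chloride, CC(C)(C)[Si](C)(C)Cl
Why: Standard double silylation of a catechol; it removes the acidic protons before lithiation, and neither silyloxy group is ortho to the bromine, so no silyl migration to carbon is possible after exchange.

**Step 8**
Reactants: 13 5-bromo-1,2-bis(tert-butyldimethylsilyloxy)-3-methoxybenzene, 9 (4R,6S)-4-(tert-butyldimethylsilyloxy)-6-{2-[3-methoxy-4-(triisopropylsilyloxy)phenyl]ethyl}tetrahydro-2H-pyran-2-one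
Product: 15 (4R,6S)-2-[3,4-bis(tert-butyldimethylsilyloxy)-5-methoxyphenyl]-4-(tert-butyldimethylsilyloxy)-6-{2-[3-methoxy-4-(triisopropylsilyloxy)phenyl]ethyl}tetrahydro-2H-pyran-2-ol (anomeric mixture), via aryllithium 14 (not isolated)
Conditions: n-BuLi, THF, −78 °C; then 9, THF, −78 °C; NH4Cl (aq)
Reagents that add atoms: none
Why: Bromine–lithium exchange followed by addition of the aryllithium to a δ-lactone, as in C-aryl glycoside synthesis; the lithium lactolate is stable at −78 °C, which should prevent a second addition, and the low temperature disfavours α-deprotonation and loss of the β-silyloxy group.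

**Step 9**
Reactants: 15 (4R,6S)-2-[3,4-bis(tert-butyldimethylsilyloxy)-5-methoxyphenyl]-4-(tert-butyldimethylsilyloxy)-6-{2-[3-methoxy-4-(triisopropylsilyloxy)phenyl]ethyl}tetrahydro-2H-pyran-2-ol
Product: 17 (2S,4R,6S)-2-[3,4-bis(tert-butyldimethylsilyloxy)-5-methoxyphenyl]-4-(tert-butyldimethylsilyloxy)-6-{2-[3-methoxy-4-(triisopropylsilyloxy)phenyl]ethyl}tetrahydro-2H-pyran, via oxocarbenium ion 16 (not isolated)
Conditions: Et3SiH, BF3·OEt2, CH2Cl2/MeCN, −78 to −40 °C
Reagents that add atoms: none
Why: Reductive deoxygenation of an aryl lactol: the Lewis acid ionises the anomeric hydroxyl to the aryl-stabilised oxocarbenium ion 16, whose half-chair keeps the cis silyloxy group and chain pseudo-equatorial (the alternative would place them 1,3-diaxial); hydride from the silane enters axially, so the aryl group becomes equatorial and C2 is set as S, all-cis.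

**Step 10**
Reactants: 17 (2S,4R,6S)-2-[3,4-bis(tert-butyldimethylsilyloxy)-5-methoxyphenyl]-4-(tert-butyldimethylsilyloxy)-6-{2-[3-methoxy-4-(triisopropylsilyloxy)phenyl]ethyl}tetrahydro-2H-pyran
Product: 18 (2S,4R,6S)-2-(3,4-dihydroxy-5-methoxyphenyl)-6-[2-(4-hydroxy-3-methoxyphenyl)ethyl]tetrahydro-2H-pyran-4-ol
Conditions: TBAF, AcOH, THF (degassed), 0 °C to rt
Reagents that add atoms: none
Why: Global fluoride desilylation of three aryl silyl ethers and one secondary alkyl silyl ether; the acetic acid buffer keeps the liberated catechol protonated so that it should not oxidise, and no stereocentre is touched.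

## Compound list

1 | (S)-4-(tert-butyldimethylsilyloxy)cyclopent-2-en-1-one | O=C1C=C[C@@H](O[Si](C)(C)C(C)(C)C)C1 | starting material
2 | (S)-4-(tert-butyldimethylsilyloxy)-2-iodocyclopent-2-en-1-one | O=C1C(I)=C[C@@H](O[Si](C)(C)C(C)(C)C)C1 | intermediate
3 | 2-methoxy-4-vinylphenol (4-vinylguaiacol) | COc1cc(C=C)ccc1O | starting material
4 | triisopropyl(2-methoxy-4-vinylphenoxy)silane | COc1cc(C=C)ccc1O[Si](C(C)C)(C(C)C)C(C)C | intermediate
5 | 9-{2-[3-methoxy-4-(triisopropylsilyloxy)phenyl]ethyl}-9-borabicyclo[3.3.1]nonane (formed in the flask) | COc1cc(CCB2C3CCCC2CCC3)ccc1O[Si](C(C)C)(C(C)C)C(C)C | intermediate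
6 | (S)-4-(tert-butyldimethylsilyloxy)-2-{2-[3-methoxy-4-(triisopropylsilyloxy)phenyl]ethyl}cyclopent-2-en-1-one | COc1cc(CCC2=C[C@@H](O[Si](C)(C)C(C)(C)C)CC2=O)ccc1O[Si](C(C)C)(C(C)C)C(C)C | intermediate
7 | (2S,4R)-4-(tert-butyldimethylsilyloxy)-2-{2-[3-methoxy-4-(triisopropylsilyloxy)phenyl]ethyl}cyclopentan-1-one (2,4-cis) | COc1cc(CC[C@H]2C[C@@H](O[Si](C)(C)C(C)(C)C)CC2=O)ccc1O[Si](C(C)C)(C(C)C)C(C)C | intermediate
8 | Criegee adduct: (2S,4R)-4-(tert-butyldimethylsilyloxy)-1-hydroxy-2-{2-[3-methoxy-4-(triisopropylsilyloxy)phenyl]ethyl}cyclopentyl 3-chloroperoxybenzoate, C1 unassigned (formed in the flask) | COc1cc(CC[C@H]2C[C@@H](O[Si](C)(C)C(C)(C)C)CC2(O)OOC(=O)c2cccc(Cl)c2)ccc1O[Si](C(C)C)(C(C)C)C(C)C | intermediate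
9 | (4R,6S)-4-(tert-butyldimethylsilyloxy)-6-{2-[3-methoxy-4-(triisopropylsilyloxy)phenyl]ethyl}tetrahydro-2H-pyran-2-one (4,6-cis) | COc1cc(CC[C@H]2C[C@@H](O[Si](C)(C)C(C)(C)C)CC(=O)O2)ccc1O[Si](C(C)C)(C(C)C)C(C)C | intermediate
10 | 5-bromo-2-hydroxy-3-methoxybenzaldehyde | COc1cc(Br)cc(C=O)c1O | starting material
11 | 5-bromo-2-hydroxy-3-methoxyphenyl formate (formed in the flask) | COc1cc(Br)cc(OC=O)c1O | intermediate
12 | 5-bromo-3-methoxybenzene-1,2-diol | COc1cc(Br)cc(O)c1O | intermediate
13 | 5-bromo-1,2-bis(tert-butyldimethylsilyloxy)-3-methoxybenzene | COc1cc(Br)cc(O[Si](C)(C)C(C)(C)C)c1O[Si](C)(C)C(C)(C)C | intermediate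
14 | [3,4-bis(tert-butyldimethylsilyloxy)-5-methoxyphenyl]lithium (formed in the flask) | COc1cc([Li])cc(O[Si](C)(C)C(C)(C)C)c1O[Si](C)(C)C(C)(C)C | intermediate
15 | (4R,6S)-2-[3,4-bis(tert-butyldimethylsilyloxy)-5-methoxyphenyl]-4-(tert-butyldimethylsilyloxy)-6-{2-[3-methoxy-4-(triisopropylsilyloxy)phenyl]ethyl}tetrahydro-2H-pyran-2-ol, anomeric centre unassigned | COc1cc(CC[C@H]2C[C@@H](O[Si](C)(C)C(C)(C)C)CC(O)(c3cc(O[Si](C)(C)C(C)(C)C)c(O[Si](C)(C)C(C)(C)C)c(OC)c3)O2)ccc1O[Si](C(C)C)(C(C)C)C(C)C | intermediate
16 | (2S,4R)-6-[3,4-bis(tert-butyldimethylsilyloxy)-5-methoxyphenyl]-4-(tert-butyldimethylsilyloxy)-2-{2-[3-methoxy-4-(triisopropylsilyloxy)phenyl]ethyl}-3,4-dihydro-2H-pyran-1-ium, the oxocarbenium ion (formed in the flask) | COc1cc(CC[C@H]2C[C@@H](O[Si](C)(C)C(C)(C)C)CC(c3cc(O[Si](C)(C)C(C)(C)C)c(O[Si](C)(C)C(C)(C)C)c(OC)c3)=[O+]2)ccc1O[Si](C(C)C)(C(C)C)C(C)C | intermediate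
17 | (2S,4R,6S)-2-[3,4-bis(tert-butyldimethylsilyloxy)-5-methoxyphenyl]-4-(tert-butyldimethylsilyloxy)-6-{2-[3-methoxy-4-(triisopropylsilyloxy)phenyl]ethyl}tetrahydro-2H-pyran (all-cis) | COc1cc(CC[C@H]2C[C@@H](O[Si](C)(C)C(C)(C)C)C[C@@H](c3cc(O[Si](C)(C)C(C)(C)C)c(O[Si](C)(C)C(C)(C)C)c(OC)c3)O2)ccc1O[Si](C(C)C)(C(C)C)C(C)C | intermediate
18 | (2S,4R,6S)-2-(3,4-dihydroxy-5-methoxyphenyl)-6-[2-(4-hydroxy-3-methoxyphenyl)ethyl]tetrahydro-2H-pyran-4-ol | COc1cc(CC[C@H]2C[C@@H](O)C[C@@H](c3cc(O)c(O)c(OC)c3)O2)ccc1O | target

## Step count and least certain steps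

Total: 10 steps. Longest linear sequence: 7 steps (steps 1, 3, 4, 5, 8, 9 and 10).

**Step 5 (key step).** The most likely trouble is a slow oxygen insertion on the cyclopentanone, which would leave time for loss of silanol by β-elimination, for epimerisation at the α-carbon, or for peracid attack on ring A. Migration of the wrong α-carbon is the less likely failure. The fallback sets out from 6, returns at 9, and cleaves the same C1–C5 bond by ozonolysis instead of migration. Rhodium-catalysed 1,4-hydrosilylation of 6 (Et3SiH, RhCl(PPh3)3) should give the regiodefined triethylsilyl enol ether F1. Ozonolysis with reductive work-up should give the 5-oxo acid F2. Selective removal of the alkyl silyl group (HF·pyridine) should give the β-hydroxy ketone F3. Hydroxyl-directed reduction with Me4NBH(OAc)3 (Evans–Saksena) should give the anti-diol acid F4, which re-creates C5 from the surviving C3 stereocentre. Acid-catalysed lactonisation should give the hydroxy lactone F5, and silylation with TBSCl and imidazole gives 9. The detour also bypasses step 4.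

**Step 4.** Poor facial selectivity, or hydrogenolysis of the allylic C–O bond on the metal surface, is the main risk. The fallback sets out from 6, returns at 7, and replaces steric control by hydroxyl direction. Reagent-controlled Corey–Bakshi–Shibata reduction ((R)-methyl oxazaborolidine, BH3·SMe2, enantiomer chosen by the usual model) should give the trans allylic alcohol F6. Homogeneous hydrogenation with [Ir(cod)(PCy3)(py)]PF6 should deliver hydrogen from the hydroxyl face, which is the face opposite the silyloxy group, to give the cyclopentanol F7. Oxidation with Dess–Martin periodinane buffered with NaHCO3 gives 7.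

**Step 8.** The aryllithium may act as a base: deprotonation next to the lactone carbonyl followed by loss of silyloxide, or a second addition if the lactolate collapses. The fallback sets out from 9, returns at 17, and moves the addition to the aldehyde oxidation level. Reduction with i-Bu2AlH at −78 °C should give the lactol F8. Excess 14 should add to its open aldehyde form to give the 1,5-diol F9 as a mixture at C1. A catalytic acid should then ionise the electron-rich benzylic alcohol so that the C5 hydroxyl closes the ring under thermodynamic control to the all-equatorial 17. This fallback also bypasses step 9.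

**Step 9.** Reionisation of the para-oxygenated benzylic C–O bond of the product may lead to reductive ring opening; erosion of the axial selectivity and partial silyl loss are further risks. The fallback sets out from 15, returns at 17, and replaces ionic reduction by surface hydrogenation. Dehydration of 15 (MsCl, Et3N) should give the cyclic enol ether F10. Hydrogenation over Rh/Al2O3 should add from the face opposite the allylic silyloxy group and the chain, placing the aryl group cis to both.

## Further compounds

F1 | step 5 | tert-butyl{[(1R)-3-{2-[3-methoxy-4-(triisopropylsilyloxy)phenyl]ethyl}-4-(triethylsilyloxy)cyclopent-3-en-1-yl]oxy}dimethylsilane | COc1cc(CCC2=C(O[Si](CC)(CC)CC)C[C@H](O[Si](C)(C)C(C)(C)C)C2)ccc1O[Si](C(C)C)(C(C)C)C(C)C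
F2 | step 5 | (R)-3-(tert-butyldimethylsilyloxy)-7-[3-methoxy-4-(triisopropylsilyloxy)phenyl]-5-oxoheptanoic acid | COc1cc(CCC(=O)C[C@@H](O[Si](C)(C)C(C)(C)C)CC(=O)O)ccc1O[Si](C(C)C)(C(C)C)C(C)C
F3 | step 5 | (R)-3-hydroxy-7-[3-methoxy-4-(triisopropylsilyloxy)phenyl]-5-oxoheptanoic acid | COc1cc(CCC(=O)C[C@@H](O)CC(=O)O)ccc1O[Si](C(C)C)(C(C)C)C(C)C
F4 | step 5 | (3R,5S)-3,5-dihydroxy-7-[3-methoxy-4-(triisopropylsilyloxy)phenyl]heptanoic acid (anti) | COc1cc(CC[C@H](O)C[C@@H](O)CC(=O)O)ccc1O[Si](C(C)C)(C(C)C)C(C)C
F5 | step 5 | (4R,6S)-4-hydroxy-6-{2-[3-methoxy-4-(triisopropylsilyloxy)phenyl]ethyl}tetrahydro-2H-pyran-2-one | COc1cc(CC[C@H]2C[C@@H](O)CC(=O)O2)ccc1O[Si](C(C)C)(C(C)C)C(C)C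
F6 | step 4 | (1S,4S)-4-(tert-butyldimethylsilyloxy)-2-{2-[3-methoxy-4-(triisopropylsilyloxy)phenyl]ethyl}cyclopent-2-en-1-ol (1,4-trans) | COc1cc(CCC2=C[C@@H](O[Si](C)(C)C(C)(C)C)C[C@@H]2O)ccc1O[Si](C(C)C)(C(C)C)C(C)C
F7 | step 4 | (1S,2S,4R)-4-(tert-butyldimethylsilyloxy)-2-{2-[3-methoxy-4-(triisopropylsilyloxy)phenyl]ethyl}cyclopentan-1-ol | COc1cc(CC[C@H]2C[C@@H](O[Si](C)(C)C(C)(C)C)C[C@@H]2O)ccc1O[Si](C(C)C)(C(C)C)C(C)C
F8 | step 8 | (4R,6S)-4-(tert-butyldimethylsilyloxy)-6-{2-[3-methoxy-4-(triisopropylsilyloxy)phenyl]ethyl}tetrahydro-2H-pyran-2-ol, anomeric centre unassigned | COc1cc(CC[C@H]2C[C@@H](O[Si](C)(C)C(C)(C)C)CC(O)O2)ccc1O[Si](C(C)C)(C(C)C)C(C)C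
F9 | step 8 | (3R,5S)-1-[3,4-bis(tert-butyldimethylsilyloxy)-5-methoxyphenyl]-3-(tert-butyldimethylsilyloxy)-7-[3-methoxy-4-(triisopropylsilyloxy)phenyl]heptane-1,5-diol, C1 unassigned | COc1cc(CC[C@H](O)C[C@@H](O[Si](C)(C)C(C)(C)C)CC(O)c2cc(O[Si](C)(C)C(C)(C)C)c(O[Si](C)(C)C(C)(C)C)c(OC)c2)ccc1O[Si](C(C)C)(C(C)C)C(C)C
F10 | step 9 | (2S,4R)-6-[3,4-bis(tert-butyldimethylsilyloxy)-5-methoxyphenyl]-4-(tert-butyldimethylsilyloxy)-2-{2-[3-methoxy-4-(triisopropylsilyloxy)phenyl]ethyl}-3,4-dihydro-2H-pyran | COc1cc(CC[C@H]2C[C@@H](O[Si](C)(C)C(C)(C)C)C=C(c3cc(O[Si](C)(C)C(C)(C)C)c(O[Si](C)(C)C(C)(C)C)c(OC)c3)O2)ccc1O[Si](C(C)C)(C(C)C)C(C)C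
A1 | alternative 1 | 1-[3,4-bis(benzyloxy)-5-methoxyphenyl]-2-{2-[(S)-4-(4-benzyloxy-3-methoxyphenyl)-2-(tert-butyldimethylsilyloxy)butyl]-1,3-dithian-2-yl}ethan-1-ol, carbinol centre unassigned | COc1cc(CC[C@H](O[Si](C)(C)C(C)(C)C)CC2(CC(O)c3cc(OCc4ccccc4)c(OCc4ccccc4)c(OC)c3)SCCCS2)ccc1OCc1ccccc1
A2 | alternative 1 | (S)-2-[2-(4-benzyloxy-3-methoxyphenyl)ethyl]oxirane | COc1cc(CC[C@H]2CO2)ccc1OCc1ccccc1
A3 | alternative 1 | 2-[3,4-bis(benzyloxy)-5-methoxyphenyl]oxirane, configuration unassigned | COc1cc(C2CO2)cc(OCc2ccccc2)c1OCc1ccccc1
A4 | alternative 1 | tert-butyl(1,3-dithian-2-yl)dimethylsilane | CC(C)(C)[Si](C)(C)C1SCCCS1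
A5 | alternative 2 | (2S,6S)-2-[3,4-bis(benzyloxy)-5-methoxyphenyl]-6-[2-(3-methoxy-4-pivaloyloxyphenyl)ethyl]tetrahydro-4H-pyran-4-one (2,6-cis) | COc1cc(CC[C@H]2CC(=O)C[C@@H](c3cc(OCc4ccccc4)c(OCc4ccccc4)c(OC)c3)O2)ccc1OC(=O)C(C)(C)C
A6 | alternative 2 | (S)-4-{[3,4-bis(benzyloxy)-5-methoxybenzyl]oxy}-6-(3-methoxy-4-pivaloyloxyphenyl)hex-1-en-2-yl acetate | COc1cc(CC[C@@H](CC(=C)OC(C)=O)OCc2cc(OCc3ccccc3)c(OCc3ccccc3)c(OC)c2)ccc1OC(=O)C(C)(C)C
A7 | alternative 3 | (2S,6S)-2-[3,4-bis(benzyloxy)-5-methoxyphenyl]-6-[2-(4-benzyloxy-3-methoxyphenyl)ethyl]tetrahydro-4H-pyran-4-one (2,6-cis) | COc1cc(CC[C@H]2CC(=O)C[C@@H](c3cc(OCc4ccccc4)c(OCc4ccccc4)c(OC)c3)O2)ccc1OCc1ccccc1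
A8 | alternative 3 | (2R,6S)-2-[2-(4-benzyloxy-3-methoxyphenyl)ethyl]-6-[3,4-bis(benzyloxy)-5-methoxyphenyl]-4-methylene-1,3-dioxane (2,6-cis) | COc1cc(CC[C@H]2OC(=C)C[C@@H](c3cc(OCc4ccccc4)c(OCc4ccccc4)c(OC)c3)O2)ccc1OCc1ccccc1
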